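## Retrosynthetic overview

1. The bromotetrahydropyran is closed last: the C–O and C5–Br bonds come from an anodic, bromide-mediated 6-endo bromoetherification of the prenyl carbinol 12.
2. The prenyl group of 12 comes from allyl compound 10 by cross-metathesis; the allyl group is kept until then because it is inert to electrophilic bromine.
3. The ring Br/Cl pair of 10 comes from cyclohexenyl carbinol 9 by a new hydroxyl-relayed (hypobromite) bromochlorination. It is designed to put Br cis and Cl trans to the side chain, the opposite of what free BrCl would give.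
4. Carbinol 9 comes from hydroxy ketone 7 by Mitsunobu inversion/acetylation and Felkin–Anh methyl addition. Ketone 7 comes from a hydroxyl-directed Diels–Alder of enone 5 with isoprene.
5. Enone 5 comes from methyl (R)-glycidate (L-serine-derived), the only source of chirality. Ring order: cyclohexene first, tetrahydropyran last.

Assumption: operations run in one flask without isolating an intermediate count as one step; only skeleton-building compounds are numbered, and auxiliary reagents are given by name and SMILES.

## Route

**Step 1**
Reactants: 1, methyl (R)-glycidate; 2, vinylmagnesium bromide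
Product: 3, methyl (2R)-2-hydroxypent-4-enoate
Conditions: CH2=CHMgBr (1.3 equiv), CuI (10 mol %), THF, −40 °C; aq. NH4Cl
Reagents that add atoms: vinylmagnesium bromide (2), C=C[Mg]Br
Why: Cu-catalysed Grignard opening of the glycidic ester occurs by SN2 at the unsubstituted C3, so the C2 stereocentre is carried over unchanged.

**Step 2**
Reactants: 3, methyl (2R)-2-hydroxypent-4-enoate; 2, vinylmagnesium bromide
Product: 5, (4R)-4-hydroxyhepta-1,6-dien-3-one, via 4, (2R)-2-hydroxy-N-methoxy-N-methylpent-4-enamide (not isolated)
Conditions: MeNHOMe·HCl, i-PrMgCl, THF, −20 °C; then CH2=CHMgBr, 0 °C; inverse quench into cold 1 M HCl; use crude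
Reagents that add atoms: vinylmagnesium bromide (2), C=C[Mg]Br (the N,O-dimethylhydroxylamine is lost again)
Why: One-pot ester to Weinreb amide to ketone; the magnesium chelate stops vinyl addition at the ketone stage, and the α-alkoxide suppresses enolisation, so the carbinol centre is untouched.

**Step 3**
Reactants: 5, (4R)-4-hydroxyhepta-1,6-dien-3-one; 6, isoprene
Product: 7, (2R)-2-hydroxy-1-[(1R)-4-methylcyclohex-3-en-1-yl]pent-4-en-1-one
Conditions: isoprene (5 equiv), ZnCl2 (1.0 equiv), CH2Cl2, −45 °C
Reagents that add atoms: isoprene (6), CC(=C)C=C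
Why: Lewis-acid Diels–Alder with "para" regiochemistry; the α′-hydroxy enone reacts as the chelated, syn-planar s-cis conformer (Masamune-type 1,4-induction), so isoprene adds to the face anti to the allyl group on the carbinol carbon, setting C1′ as R.

**Step 4**
Reactants: 7, (2R)-2-hydroxy-1-[(1R)-4-methylcyclohex-3-en-1-yl]pent-4-en-1-one
Product: 8, (2S)-1-[(1R)-4-methylcyclohex-3-en-1-yl]-1-oxopent-4-en-2-yl acetate
Conditions: AcOH, PPh3, DIAD, THF, 0 °C
Reagents that add atoms: acetic acid, CC(=O)O
Why: Mitsunobu esterification; SN2 displacement at the carbonyl-activated secondary carbinol inverts it (R to S) and installs the target's acetate in the same operation.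

**Step 5**
Reactants: 8, (2S)-1-[(1R)-4-methylcyclohex-3-en-1-yl]-1-oxopent-4-en-2-yl acetate
Product: 9, (2S,3S)-2-hydroxy-2-[(1R)-4-methylcyclohex-3-en-1-yl]hex-5-en-3-yl acetate
Conditions: MeLi/CeCl3 (MeCeCl2), THF, −78 °C; AcOH quench at −78 °C
Reagents that add atoms: methyllithium, [Li]C
Why: Non-chelating, weakly basic organocerium adds to the ketone in preference to the acetate; polar Felkin–Anh addition (acetoxy anti to the incoming methyl, attack past H) sets the tertiary carbinol as 2S (OH and OAc syn along the ring–C2–C3–C4 chain).

**Step 6**
Reactants: 9, (2S,3S)-2-hydroxy-2-[(1R)-4-methylcyclohex-3-en-1-yl]hex-5-en-3-yl acetate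
Product: 10, (2S,3S)-2-[(1R,3R,4R)-3-bromo-4-chloro-4-methylcyclohexyl]-2-hydroxyhex-5-en-3-yl acetate
Conditions: i-PrMgCl (1.0 equiv), CH2Cl2/THF, −78 °C; NBS (1.0 equiv), dark, 10 min; then Et4NCl (5 equiv), HFIP (3 equiv), 0.01 M, −78 → −40 °C
Reagents that add atoms: N-bromosuccinimide, O=C1CCC(=O)N1Br; tetraethylammonium chloride, CC[N+](CC)(CC)CC.[Cl-]
Why: Proposed new method: hydroxyl-relayed bromochlorination — the tertiary alkoxide is converted into its hypobromite, the only Br(+) carrier present, which hands Br to C3′ through a six-membered O–Br···C3′ transition state reachable only on the alkene face syn to the side chain; the tethered oxygen sits on that same face and cannot open the bromonium, so external chloride attacks the tertiary C4′ anti (Markovnikov), and ring flip leaves Br cis and Cl trans to the side chain, both equatorial (3′R,4′R), where free BrCl would give the opposite, diaxial isomer; the monosubstituted allyl alkene is far less nucleophilic and is left alone; closest known chemistry is ionic addition of tert-alkyl hypobromites to alkenes, alkoxide-templated Ti-mediated bromochlorination of allylic alcohols, and hydroxyl-directed epoxidation.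

**Step 7**
Reactants: 10, (2S,3S)-2-[(1R,3R,4R)-3-bromo-4-chloro-4-methylcyclohexyl]-2-hydroxyhex-5-en-3-yl acetate; 11, 2-methylbut-2-ene
Product: 12, (2S,3S)-2-[(1R,3R,4R)-3-bromo-4-chloro-4-methylcyclohexyl]-2-hydroxy-6-methylhept-5-en-3-yl acetate
Conditions: Grubbs II (5 mol %), 2-methylbut-2-ene/CH2Cl2, 35 °C
Reagents that add atoms: 2-methylbut-2-ene (11), CC=C(C)C
Why: Olefin cross-metathesis converts the terminal allyl group into the prenyl group; alkyl halides, the acetate and the tertiary alcohol are tolerated and no stereocentre is touched.

**Step 8**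
Reactants: 12, (2S,3S)-2-[(1R,3R,4R)-3-bromo-4-chloro-4-methylcyclohexyl]-2-hydroxy-6-methylhept-5-en-3-yl acetate
Product: 13, acetylcaespitol, (2S,3S,5S)-5-bromo-2-[(1R,3R,4R)-3-bromo-4-chloro-4-methylcyclohexyl]-2,6,6-trimethyloxan-3-yl acetate
Conditions: undivided cell, graphite anode | Pt cathode, Et4NBr (2 equiv), MeCN/HFIP 9:1, constant current, 2.2 F mol⁻¹, 0 °C
Reagents that add atoms: tetraethylammonium bromide, CC[N+](CC)(CC)CC.[Br-]
Why: Anodic oxidation of bromide gives Br(+), and the tertiary hydroxyl opens the bromonium at the tertiary carbon (6-endo, Markovnikov bromoetherification); in the chair transition state the cyclohexyl group is equatorial and the C2 methyl axial (the alternative puts cyclohexyl syn-diaxial to a C6 methyl), and Br is necessarily equatorial (anti to the forming C–O bond), which sets C5 as S with OAc axial.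

## Compound list

1 | methyl (R)-glycidate | COC(=O)[C@H]1CO1 | starting material
2 | vinylmagnesium bromide | C=C[Mg]Br | starting material
3 | methyl (2R)-2-hydroxypent-4-enoate | COC(=O)[C@H](O)CC=C | intermediate
4 | (2R)-2-hydroxy-N-methoxy-N-methylpent-4-enamide (not isolated) | CON(C)C(=O)[C@H](O)CC=C | intermediate
5 | (4R)-4-hydroxyhepta-1,6-dien-3-one | C=CC(=O)[C@H](O)CC=C | intermediate
6 | isoprene | CC(=C)C=C | starting material
7 | (2R)-2-hydroxy-1-[(1R)-4-methylcyclohex-3-en-1-yl]pent-4-en-1-one | C=CC[C@@H](O)C(=O)[C@@H]1CCC(C)=CC1 | intermediate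
8 | (2S)-1-[(1R)-4-methylcyclohex-3-en-1-yl]-1-oxopent-4-en-2-yl acetate | C=CC[C@H](OC(C)=O)C(=O)[C@@H]1CCC(C)=CC1 | intermediate
9 | (2S,3S)-2-hydroxy-2-[(1R)-4-methylcyclohex-3-en-1-yl]hex-5-en-3-yl acetate | C=CC[C@H](OC(C)=O)[C@@](C)(O)[C@@H]1CCC(C)=CC1 | intermediate
10 | (2S,3S)-2-[(1R,3R,4R)-3-bromo-4-chloro-4-methylcyclohexyl]-2-hydroxyhex-5-en-3-yl acetate | C=CC[C@H](OC(C)=O)[C@@](C)(O)[C@@H]1CC[C@@](C)(Cl)[C@H](Br)C1 | intermediate
11 | 2-methylbut-2-ene | CC=C(C)C | starting material
12 | (2S,3S)-2-[(1R,3R,4R)-3-bromo-4-chloro-4-methylcyclohexyl]-2-hydroxy-6-methylhept-5-en-3-yl acetate | CC(C)=CC[C@H](OC(C)=O)[C@@](C)(O)[C@@H]1CC[C@@](C)(Cl)[C@H](Br)C1 | intermediate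
13 | acetylcaespitol | CC(=O)O[C@H]1C[C@H](Br)C(C)(C)O[C@@]1(C)[C@@H]1CC[C@@](C)(Cl)[C@H](Br)C1 | target

## Summary

Total steps: 8. Longest linear sequence: 8 (from methyl (R)-glycidate).

Steps most likely to fail:

1. **Step 6 (new hydroxyl-relayed bromochlorination).** Risks: intermolecular, undirected Br(+) transfer (giving the diaxial isomer or a bridged bromo-ether) and hypobromite homolysis. Fallback with known chemistry: on 9, run the cross-metathesis and pyran closure first (stoichiometric TBCO, chemoselective for the hydroxy-alkene). Then dihydroxylate the ring alkene (OsO4/NMO) and separate the cis-diol anti to the side chain. Convert it to the cyclic sulfate, open with LiBr at the secondary carbon (inversion, equatorial Br), hydrolyse, and exchange the tertiary OH for Cl with retention through neighbouring-bromine participation (conc. HCl or SOCl2).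

2. **Step 3 (facial selectivity of the Diels–Alder with only an allyl group as the shielding substituent).** Fallback: change the control element and the pool enantiomer. Use methyl (S)-glycidate and the O-TBS α′-silyloxy enone with a monodentate Lewis acid (Me2AlCl). The dipole-opposed (Cornforth) conformer is predicted to give the same (1′R) ring centre with the carbinol already S, so the Mitsunobu step is dropped. Felkin methyl addition, then TBAF and Ac2O, rejoin the route at 9.

3. **Step 5 (Felkin selectivity and acetate survival in the methyl addition).** Fallback: add MeMgBr to the free hydroxy ketone 7 under chelation control, which gives the same (2S) tertiary centre from the (R)-alkoxide, and acetylate with retention. Carry the 3-epi series through steps 6–8, then correct C3 on the pyran: K2CO3/MeOH, Dess–Martin oxidation, L-Selectride (equatorial hydride delivery gives the axial 3S alcohol), Ac2O.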